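Retrosynthetic overview
- Chroman numbering is O1, C2 (CMe2), C3 (CHOH), C4 (CH2), C4a, C5 (OH), C6 (acyl), C7 (OMe), C8, C8a. The end game removes two phenolic MOM groups. Before that, the C6–C(=O) bond is cut to a C6 aryllithium and the Weinreb amide of 4-(methoxymethoxy)cinnamic acid, which comes from an HWE reaction.
- The C3 stereocentre goes back to a 2,2-dimethylchroman-3-one. It is reduced under catalyst control, with the quaternary C2 set against C4H2.
- The pyran ring is first built one carbon short, as the furanone ring of a 2,2-dimethylbenzofuran-3(2H)-one. C4 is then inserted between the carbonyl carbon and the arene by a carbenoid 1,2-aryl shift.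
- Enabling feature: in the ring O1–C2–C3–C4–C4a–C8a, the oxygen-bearing C3 lies between a quaternary, O1-substituted C2 (no enolisation, poor migrating group) and a CH2 bound to a phloroglucinol-type arene (excellent migrating group). The core is therefore the aryl-shifted homologue of a ketone that a Friedel–Crafts acylation delivers, and the same ketone tells the two methoxy groups apart by chelation.
- Order of rings: oxygenated arene (bought), furanone ring (O-alkylation, then acylation), pyran ring (ring enlargement). The 4-hydroxyphenyl ring is bought.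

Key step: step 5

Remark: benzofuran numbering (O1, C2, C3, C3a, C4 to C7, C7a) is used for the five-membered-ring compounds. The aldehyde and the phosphonate of step 7 are taken as commercial.

Step 1
Reactants: 1 3,5-dimethoxyphenol; 2 2-bromo-2-methylpropanoic acid
Product: 3 2-(3,5-dimethoxyphenoxy)-2-methylpropanoic acid
Conditions: NaOH, 2-butanone, 50 °C to reflux; then aq HCl
Reagents that add atoms: none
Why: Williamson-type O-alkylation of the phenoxide by the alpha-bromo carboxylate (the standard aryloxyisobutyric acid synthesis), in which the carboxylate assists loss of bromide at the tertiary carbon, so the hindered O1–C2 bond is in place from the start.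

Step 2
Reactants: 3 2-(3,5-dimethoxyphenoxy)-2-methylpropanoic acid
Product: 5 4,6-dimethoxy-2,2-dimethyl-1-benzofuran-3(2H)-one, via mixed trifluoroacetic anhydride 4 (not isolated)
Conditions: (CF3CO)2O, CH2Cl2, 0 °C to rt
Reagents that add atoms: none
Why: Intramolecular Friedel–Crafts acylation should close the five-membered furanone ring on either of the two equivalent, doubly activated ortho positions, helped by the gem-dimethyl effect.

Step 3
Reactants: 5 4,6-dimethoxy-2,2-dimethyl-1-benzofuran-3(2H)-one
Product: 6 4-hydroxy-6-methoxy-2,2-dimethyl-1-benzofuran-3(2H)-one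
Conditions: BCl3 (1.2 equiv), CH2Cl2, −78 to 0 °C; then H2O
Reagents that add atoms: none
Why: Chelation-controlled aryl methyl ether cleavage, in which BCl3 is held between the ketone oxygen and the peri C4 methoxy oxygen, so chloride should remove only that methyl group while the remote C6 methoxy group stays.

Step 4
Reactants: 6 4-hydroxy-6-methoxy-2,2-dimethyl-1-benzofuran-3(2H)-one
Product: 7 6-methoxy-4-(methoxymethoxy)-2,2-dimethyl-1-benzofuran-3(2H)-one
Conditions: NaH, MOMCl, DMF, 0 °C
Reagents that add atoms: chloromethyl methyl ether (MOMCl), COCCl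
Why: Standard O-alkylation of the deprotonated phenol gives a MOM acetal that survives the strong bases of steps 5 and 8 and later directs the lithiation.

Step 5
Reactants: 7 6-methoxy-4-(methoxymethoxy)-2,2-dimethyl-1-benzofuran-3(2H)-one
Product: 11 7-methoxy-5-(methoxymethoxy)-2,2-dimethyl-2H-chromen-3(4H)-one, via lithium dibromomethyl carbinolate 8 (not isolated), via beta-oxido carbenoid 9 (not isolated), via lithium enolate 10 (not isolated)
Conditions: CH2Br2, lithium 2,2,6,6-tetramethylpiperidide, THF, −90 to −78 °C; then n-BuLi, −78 to 0 °C; then sat. aq NH4Cl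
Reagents that add atoms: dibromomethane, BrCBr
Why: Dibromomethyllithium, made in the presence of the ketone, adds to the C3 carbonyl (enolisation is impossible because C2 is quaternary), bromine–lithium exchange turns the carbinolate into a beta-oxido carbenoid, and loss of LiBr goes with a 1,2-shift of arene carbon C3a from the carbinolate carbon to the carbenoid carbon, giving the lithium enolate of the enlarged ketone. The closest known reaction type is the beta-oxido carbenoid one-carbon ring enlargement of cyclic ketones, a base-mediated relative of the Tiffeneau–Demjanov reaction. No ring is closed from an open chain: the five-membered ring O1–C2–C3–C3a–C7a becomes the six-membered ring O1–C2–C3–C4–C4a–C8a because the new carbon C4 is inserted into the bond between carbonyl carbon and arene. No stereocentre results, since the transient carbinolate and carbenoid centres end as the sp2 carbon C3 and the CH2 group C4, so their configurations are without consequence. The selectivity needed is migration of the arene instead of C2; it is secured by the three donor oxygens of the arene, by the p orbital at C3a that lies parallel to the out-of-plane C–Br bond and can bridge to it, and by the electron-withdrawing O1 on the quaternary C2, which makes C2 a poor migrating group. Exchange at bromine at −78 °C should outrun ring lithiation or attack on the MOM acetal, and the product is stored as an enolate that cannot eliminate because O1 sits on the non-enolisable side.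

Step 6
Reactants: 11 7-methoxy-5-(methoxymethoxy)-2,2-dimethyl-2H-chromen-3(4H)-one
Product: 12 (3R)-7-methoxy-5-(methoxymethoxy)-2,2-dimethyl-3,4-dihydro-2H-chromen-3-ol
Conditions: BH3·SMe2, (S)-5,5-diphenyl-2-methyl-3,4-propano-1,3,2-oxazaborolidine [(S)-Me-CBS, 10 mol %], THF, −20 °C; then MeOH
Reagents that add atoms: none
Why: Corey–Bakshi–Shibata reduction, in which the ketone should bind the catalyst boron anti to the bulky quaternary C2 side so that hydride reaches the face giving the (3R)-alcohol, in line with the sense known for tert-alkyl against primary-alkyl ketones with the (S)-catalyst.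

Step 7
Reactants: 13 4-(methoxymethoxy)benzaldehyde; 14 diethyl {2-[methoxy(methyl)amino]-2-oxoethyl}phosphonate
Product: 15 (E)-N-methoxy-3-[4-(methoxymethoxy)phenyl]-N-methylprop-2-enamide
Conditions: LiCl, DBU, MeCN, rt
Reagents that add atoms: none
Why: Horner–Wadsworth–Emmons olefination under Masamune–Roush conditions with a stabilised phosphonate should give the (E)-alkene under the usual thermodynamic control.

Step 8
Reactants: 12 (3R)-7-methoxy-5-(methoxymethoxy)-2,2-dimethyl-3,4-dihydro-2H-chromen-3-ol; 15 (E)-N-methoxy-3-[4-(methoxymethoxy)phenyl]-N-methylprop-2-enamide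
Product: 18 (E)-1-[(3R)-3-hydroxy-7-methoxy-5-(methoxymethoxy)-2,2-dimethyl-3,4-dihydro-2H-chromen-6-yl]-3-[4-(methoxymethoxy)phenyl]prop-2-en-1-one, via dilithiated chromanol 16 (not isolated), via tetrahedral lithium adduct 17 (not isolated)
Conditions: n-BuLi (2.3 equiv), TMEDA, THF, −20 to 0 °C; then 15, −78 to 0 °C; then sat. aq NH4Cl
Reagents that add atoms: none
Why: Directed ortho-metalation followed by Weinreb ketone synthesis, in which the C3 hydroxyl is first masked as its lithium alkoxide, the second equivalent of base should remove H6 (between the chelating OMOM group and the OMe group) rather than H8, and the aryllithium adds 1,2 to the amide to a chelated adduct that releases the enone only on work-up with the E alkene untouched.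

Step 9
Reactants: 18 (E)-1-[(3R)-3-hydroxy-7-methoxy-5-(methoxymethoxy)-2,2-dimethyl-3,4-dihydro-2H-chromen-6-yl]-3-[4-(methoxymethoxy)phenyl]prop-2-en-1-one
Product: 19 (E)-1-[(3R)-3,5-dihydroxy-7-methoxy-2,2-dimethyl-3,4-dihydro-2H-chromen-6-yl]-3-(4-hydroxyphenyl)prop-2-en-1-one (target)
Conditions: HCl (about 1 M), MeOH, rt
Reagents that add atoms: none
Why: Acid-catalysed transacetalisation removes both aryl MOM groups under conditions mild enough for the tertiary aryl ether, the C3 carbinol and the enone to persist, and the freed C5 hydroxyl is tied up in a hydrogen bond to the ketone, which slows oxa-Michael closure to the flavanone.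

Compound list
1 | 3,5-dimethoxyphenol | COc1cc(O)cc(OC)c1 | starting material
2 | 2-bromo-2-methylpropanoic acid | CC(C)(Br)C(=O)O | starting material
3 | 2-(3,5-dimethoxyphenoxy)-2-methylpropanoic acid | COc1cc(OC)cc(OC(C)(C)C(=O)O)c1 | intermediate
4 | 2-(3,5-dimethoxyphenoxy)-2-methylpropanoic trifluoroacetic anhydride (not isolated) | COc1cc(OC)cc(OC(C)(C)C(=O)OC(=O)C(F)(F)F)c1 | intermediate
5 | 4,6-dimethoxy-2,2-dimethyl-1-benzofuran-3(2H)-one | COc1cc(OC)c2C(=O)C(C)(C)Oc2c1 | intermediate
6 | 4-hydroxy-6-methoxy-2,2-dimethyl-1-benzofuran-3(2H)-one | COc1cc(O)c2C(=O)C(C)(C)Oc2c1 | intermediate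
7 | 6-methoxy-4-(methoxymethoxy)-2,2-dimethyl-1-benzofuran-3(2H)-one | COCOc1cc(OC)cc2OC(C)(C)C(=O)c12 | intermediate
8 | lithium 3-(dibromomethyl)-6-methoxy-4-(methoxymethoxy)-2,2-dimethyl-2,3-dihydro-1-benzofuran-3-olate (not isolated, C3 configuration irrelevant) | [Li+].[O-]C1(C(Br)Br)c2c(OCOC)cc(OC)cc2OC1(C)C | intermediate
9 | lithium 3-[bromo(lithio)methyl]-6-methoxy-4-(methoxymethoxy)-2,2-dimethyl-2,3-dihydro-1-benzofuran-3-olate (not isolated) | [Li]C(Br)C1([O-])c2c(OCOC)cc(OC)cc2OC1(C)C.[Li+] | intermediate
10 | lithium 7-methoxy-5-(methoxymethoxy)-2,2-dimethyl-2H-chromen-3-olate (not isolated) | [Li+].[O-]C1=Cc2c(OCOC)cc(OC)cc2OC1(C)C | intermediate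
11 | 7-methoxy-5-(methoxymethoxy)-2,2-dimethyl-2H-chromen-3(4H)-one | COCOc1cc(OC)cc2OC(C)(C)C(=O)Cc12 | intermediate
12 | (3R)-7-methoxy-5-(methoxymethoxy)-2,2-dimethyl-3,4-dihydro-2H-chromen-3-ol | COCOc1cc(OC)cc2OC(C)(C)[C@H](O)Cc12 | intermediate
13 | 4-(methoxymethoxy)benzaldehyde | COCOc1ccc(C=O)cc1 | starting material
14 | diethyl {2-[methoxy(methyl)amino]-2-oxoethyl}phosphonate | CCOP(=O)(CC(=O)N(C)OC)OCC | starting material
15 | (E)-N-methoxy-3-[4-(methoxymethoxy)phenyl]-N-methylprop-2-enamide | COCOc1ccc(/C=C/C(=O)N(C)OC)cc1 | intermediate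
16 | lithium (3R)-6-lithio-7-methoxy-5-(methoxymethoxy)-2,2-dimethyl-3,4-dihydro-2H-chromen-3-olate (not isolated) | [Li]c1c(OC)cc2OC(C)(C)[C@H]([O-])Cc2c1OCOC.[Li+] | intermediate
17 | dilithium salt of the tetrahedral adduct of 16 to 15 (not isolated, new centre undefined) | [Li+].[Li+].[O-]C(/C=C/c1ccc(OCOC)cc1)(N(C)OC)c1c(OC)cc2OC(C)(C)[C@H]([O-])Cc2c1OCOC | intermediate
18 | (E)-1-[(3R)-3-hydroxy-7-methoxy-5-(methoxymethoxy)-2,2-dimethyl-3,4-dihydro-2H-chromen-6-yl]-3-[4-(methoxymethoxy)phenyl]prop-2-en-1-one | COCOc1ccc(/C=C/C(=O)c2c(OC)cc3OC(C)(C)[C@H](O)Cc3c2OCOC)cc1 | intermediate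
19 | (E)-1-[(3R)-3,5-dihydroxy-7-methoxy-2,2-dimethyl-3,4-dihydro-2H-chromen-6-yl]-3-(4-hydroxyphenyl)prop-2-en-1-one | COc1cc2c(c(O)c1C(=O)/C=C/c1ccc(O)cc1)C[C@@H](O)C(C)(C)O2 | target

Total step count: 9. Longest linear sequence: 8 (steps 1 to 6, 8 and 9).

Steps most likely to fail

First, step 5. The hindered carbonyl, deactivated by three donor oxygens, may take up the short-lived dibromomethyllithium too slowly. Part of the carbenoid may also rearrange by shift of C2 instead of the arene.

The fallback sets out from 7 and comes back at 11. It replaces the carbenoid by an oxidative aryl shift.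
- MeLi in THF adds to 7 to give the tertiary carbinol 6-methoxy-4-(methoxymethoxy)-2,2,3-trimethyl-2,3-dihydro-1-benzofuran-3-ol F1.
- Catalytic pyridinium p-toluenesulfonate in warm toluene dehydrates it towards the only carbon that offers a beta hydrogen. This gives 6-methoxy-4-(methoxymethoxy)-2,2-dimethyl-3-methylidene-2,3-dihydro-1-benzofuran F2.
- The trivalent iodine reagent PhI(OH)OTs in 95% aqueous MeOH at 0 °C then adds to the exocyclic alkene. Departure of iodobenzene from the CH2 carbon drives the 1,2-aryl shift to 11. This is the methylenation and ring expansion sequence known for benzo-fused ketones.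
- Any phenolic MOM group lost to the acid formed is put back as in step 4.

Second, step 8. Site selectivity of the lithiation may be poor (H8 instead of H6). The alkoxide aggregate may metalate incompletely, or the aryllithium may add in a conjugate sense.

The fallback sets out from 12 and comes back at 19. It relies on chelation-controlled electrophilic acylation instead of metalation.
- HCl in MeOH frees the phenol to give (3R)-7-methoxy-2,2-dimethyl-3,4-dihydro-2H-chromene-3,5-diol F3.
- Ac2O with BF3·OEt2 at 60 °C acetylates the C3 hydroxyl. It places the C-acetyl group at C6, the only ring position next to the free phenol where a boron chelate can form. This gives (3R)-6-acetyl-5-hydroxy-7-methoxy-2,2-dimethyl-3,4-dihydro-2H-chromen-3-yl acetate F4.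
- Claisen–Schmidt condensation with aldehyde 13 (KOH, EtOH, rt) builds the E enone and saponifies the acetate in the same pot. This gives (E)-1-[(3R)-3,5-dihydroxy-7-methoxy-2,2-dimethyl-3,4-dihydro-2H-chromen-6-yl]-3-[4-(methoxymethoxy)phenyl]prop-2-en-1-one F5.
- The conditions of step 9 remove the last MOM group to give 19.

Third, step 3. In the five-membered ketone the carbonyl and peri methoxy oxygens are splayed apart. Chelation may therefore be weak, and discrimination between the two methyl ethers may be lost.

The fallback sets out from 5 and comes back at 6. It replaces selective cleavage by exhaustive cleavage and selective re-alkylation.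
- Excess BBr3 in CH2Cl2 gives 4,6-dihydroxy-2,2-dimethyl-1-benzofuran-3(2H)-one F6.
- One equivalent of MeI with K2CO3 in acetone should methylate the more acidic and less hindered C6 hydroxyl, which is para to the carbonyl. The C4 hydroxyl next to the ketone is left free.

Further compounds
F1 | step 5 | 6-methoxy-4-(methoxymethoxy)-2,2,3-trimethyl-2,3-dihydro-1-benzofuran-3-ol | COCOc1cc(OC)cc2OC(C)(C)C(C)(O)c12
F2 | step 5 | 6-methoxy-4-(methoxymethoxy)-2,2-dimethyl-3-methylidene-2,3-dihydro-1-benzofuran | COCOc1cc(OC)cc2OC(C)(C)C(=C)c12
F3 | step 8 | (3R)-7-methoxy-2,2-dimethyl-3,4-dihydro-2H-chromene-3,5-diol | COc1cc(O)c2c(c1)OC(C)(C)[C@H](O)C2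
F4 | step 8 | (3R)-6-acetyl-5-hydroxy-7-methoxy-2,2-dimethyl-3,4-dihydro-2H-chromen-3-yl acetate | CC(=O)c1c(OC)cc2OC(C)(C)[C@H](OC(C)=O)Cc2c1O
F5 | step 8 | (E)-1-[(3R)-3,5-dihydroxy-7-methoxy-2,2-dimethyl-3,4-dihydro-2H-chromen-6-yl]-3-[4-(methoxymethoxy)phenyl]prop-2-en-1-one | COCOc1ccc(/C=C/C(=O)c2c(OC)cc3OC(C)(C)[C@H](O)Cc3c2O)cc1
F6 | step 3 | 4,6-dihydroxy-2,2-dimethyl-1-benzofuran-3(2H)-one | Oc1cc(O)c2C(=O)C(C)(C)Oc2c1
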